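Rings: A and D (biaryl), B (catechol-type), C (para-phenylene). The 16-membered ring is opened at the diaryl ether, between the ring B ether carbon and the ring C oxygen. The key step exploits the hydroxyl-bearing ring B carbon next to that ether carbon: in the precursor it carries a formyl group, which activates the neighbouring fluoride for SNAr by the ring C phenoxide (freed in the flask from its silyl ether), so one operation forms the ether and closes the macrocycle; Baeyer–Villiger oxidation later turns formyl into hydroxyl. The precursor is an open tetra-aryl chain built by two B-alkyl Suzuki couplings and one biaryl Suzuki coupling.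

Key step: step 5

Remark: the target has no stereocentre and its biaryl axis carries no descriptor, so only the constitution is addressed; ring A is the biaryl ring with hydroxyl para to the biaryl bond, ring D the one with hydroxyl ortho to it; 1, 2, 5 and 8 are taken as catalogue compounds.

Step 1
Reactants: 1 tert-butyldimethyl(4-vinylphenoxy)silane; 2 2-bromo-1-iodo-3-methoxybenzene
Product: 4 [4-[2-(2-bromo-3-methoxyphenyl)ethyl]phenoxy](tert-butyl)dimethylsilane, via B-alkyl-9-BBN adduct 3 (not isolated)
Conditions: 9-BBN, THF, 0 °C → rt; then 2, PdCl2(dppf) (3 mol %), 3 M aq K3PO4, THF, 60 °C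
Reagents that add atoms: none
Why: Anti-Markovnikov hydroboration puts boron on the terminal carbon, and the B-alkyl Suzuki–Miyaura coupling should then occur at the C–I bond only, because zerovalent palladium inserts into C–I far faster than into the C–Br bond flanked on both sides.

Step 2
Reactants: 4 [4-[2-(2-bromo-3-methoxyphenyl)ethyl]phenoxy](tert-butyl)dimethylsilane; 5 (2-formyl-4-methoxyphenyl)boronic acid
Product: 6 2-[2-[2-[4-(tert-butyldimethylsilyloxy)phenyl]ethyl]-6-methoxyphenyl]-5-methoxybenzaldehyde
Conditions: 5 (1.5 equiv), Pd(OAc)2 (5 mol %), SPhos (10 mol %), K3PO4, toluene/H2O (10:1), 90 °C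
Reagents that add atoms: none
Why: Suzuki–Miyaura biaryl coupling in which the bulky, electron-rich SPhos ligand should permit oxidative addition at the doubly ortho-substituted bromide and fast transmetalation, the excess of 5 offsetting protodeboronation, while aldehyde and aryl silyl ether tolerate K3PO4.

Step 3
Reactants: 6 2-[2-[2-[4-(tert-butyldimethylsilyloxy)phenyl]ethyl]-6-methoxyphenyl]-5-methoxybenzaldehyde
Product: 7 tert-butyl[4-[2-[2-(2-ethenyl-4-methoxyphenyl)-3-methoxyphenyl]ethyl]phenoxy]dimethylsilane
Conditions: MePPh3Br, KOtBu, THF, 0 °C → rt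
Reagents that add atoms: methyltriphenylphosphonium bromide, C[P+](c1ccccc1)(c1ccccc1)c1ccccc1.[Br-]
Why: Wittig methylenation of a non-enolizable aryl aldehyde with the unstabilized ylide; no other group in 6 reacts with the ylide.

Step 4
Reactants: 7 tert-butyl[4-[2-[2-(2-ethenyl-4-methoxyphenyl)-3-methoxyphenyl]ethyl]phenoxy]dimethylsilane; 8 4-bromo-2-fluorobenzaldehyde
Product: 10 4-[2-[2-[2-[2-[4-(tert-butyldimethylsilyloxy)phenyl]ethyl]-6-methoxyphenyl]-5-methoxyphenyl]ethyl]-2-fluorobenzaldehyde, via B-alkyl-9-BBN adduct 9 (not isolated)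
Conditions: 9-BBN (1.05 equiv), THF, rt; then 3 M aq K3PO4, 8, PdCl2(dppf) (5 mol %), THF, 60 °C
Reagents that add atoms: none
Why: Hydroboration/B-alkyl Suzuki–Miyaura coupling again: the C–Br bond para to the formyl group is activated for oxidative addition, the C–F bond is inert to palladium, and the aryl aldehyde should be tolerated under K3PO4 once the aqueous base has destroyed residual B–H.

Step 5
Reactants: 10 4-[2-[2-[2-[2-[4-(tert-butyldimethylsilyloxy)phenyl]ethyl]-6-methoxyphenyl]-5-methoxyphenyl]ethyl]-2-fluorobenzaldehyde
Product: 12 macrocyclic aldehyde (16-membered framework of the target with formyl in place of the ring B hydroxyl and methyl ethers on the ring A and ring D oxygens), via cesium phenoxide 11 (not isolated)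
Conditions: CsF (5 equiv), DMF, 90 °C, slow addition of 10 to a final 0.002 M
Reagents that add atoms: none
Why: Intramolecular SNAr (addition–elimination): fluoride attacks silicon of 10 and frees the ring C phenoxide 11, which adds to the fluorine-bearing ring B carbon; the Meisenheimer anion is stabilised by the formyl group on the neighbouring carbon, and loss of fluoride restores the arene. The closest known reaction type is the SNAr macroetherification of ortho-activated fluoroarenes by phenoxides used for cyclic diaryl ether natural products, combined with the fluoride-mediated coupling of aryl silyl ethers with activated aryl fluorides. One ring is closed, the 16-membered macrocycle, by attack of the tethered phenoxide oxygen on an aromatic carbon that becomes a ring member while fluoride leaves outside the ring; the two saturated two-carbon bridges let the chain fold. No stereocentre is formed, and the biaryl axis stays unspecified as in the target. The step needs ring closure to beat intermolecular etherification, which high dilution with slow addition should secure, and it needs one nucleophile and one electrophilic site, which the methyl ethers on rings A and D and the single fluoride ortho to an acceptor secure. The formyl group has no alpha-hydrogen and should survive the basic medium.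

Step 6
Reactants: 12 macrocyclic aldehyde
Product: 14 ring A, ring D di-O-methyl derivative of the target (free hydroxyl on ring B), via aryl formate 13 (not isolated)
Conditions: mCPBA, CH2Cl2, 0 °C → rt; then K2CO3 (cat.), MeOH, rt
Reagents that add atoms: mCPBA (3-chloroperoxybenzoic acid), OOC(=O)c1cccc(Cl)c1
Why: Baeyer–Villiger (Dakin-type) oxidation: in the Criegee adduct the aryl group should migrate in preference to hydride because the ortho-aryloxy and para-alkyl groups make ring B electron-rich, and the formate is then cleaved by methanolysis.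

Step 7
Reactants: 14 ring A, ring D di-O-methyl derivative of the target
Product: 15 target
Conditions: BBr3, CH2Cl2, −78 °C → rt; then H2O
Reagents that add atoms: none
Why: Lewis-acid-mediated cleavage of the two aryl methyl ethers with BBr3 (bromide attacks the methyl group of the boron-complexed ether), which should leave the diaryl ether and the bibenzyl bridges untouched.

Compound list
1 | tert-butyldimethyl(4-vinylphenoxy)silane | C=Cc1ccc(O[Si](C)(C)C(C)(C)C)cc1 | starting material
2 | 2-bromo-1-iodo-3-methoxybenzene | COc1cccc(I)c1Br | starting material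
3 | 9-[2-[4-(tert-butyldimethylsilyloxy)phenyl]ethyl]-9-borabicyclo[3.3.1]nonane (formed in the flask) | CC(C)(C)[Si](C)(C)Oc1ccc(CCB2C3CCCC2CCC3)cc1 | intermediate
4 | [4-[2-(2-bromo-3-methoxyphenyl)ethyl]phenoxy](tert-butyl)dimethylsilane | COc1cccc(CCc2ccc(O[Si](C)(C)C(C)(C)C)cc2)c1Br | intermediate
5 | (2-formyl-4-methoxyphenyl)boronic acid | COc1ccc(B(O)O)c(C=O)c1 | starting material
6 | 2-[2-[2-[4-(tert-butyldimethylsilyloxy)phenyl]ethyl]-6-methoxyphenyl]-5-methoxybenzaldehyde | COc1ccc(-c2c(OC)cccc2CCc2ccc(O[Si](C)(C)C(C)(C)C)cc2)c(C=O)c1 | intermediate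
7 | tert-butyl[4-[2-[2-(2-ethenyl-4-methoxyphenyl)-3-methoxyphenyl]ethyl]phenoxy]dimethylsilane | COc1ccc(-c2c(OC)cccc2CCc2ccc(O[Si](C)(C)C(C)(C)C)cc2)c(C=C)c1 | intermediate
8 | 4-bromo-2-fluorobenzaldehyde | O=Cc1ccc(Br)cc1F | starting material
9 | 9-[2-[2-[2-[2-[4-(tert-butyldimethylsilyloxy)phenyl]ethyl]-6-methoxyphenyl]-5-methoxyphenyl]ethyl]-9-borabicyclo[3.3.1]nonane (formed in the flask) | COc1ccc(-c2c(OC)cccc2CCc2ccc(O[Si](C)(C)C(C)(C)C)cc2)c(CCB2C3CCCC2CCC3)c1 | intermediate
10 | 4-[2-[2-[2-[2-[4-(tert-butyldimethylsilyloxy)phenyl]ethyl]-6-methoxyphenyl]-5-methoxyphenyl]ethyl]-2-fluorobenzaldehyde | COc1ccc(-c2c(OC)cccc2CCc2ccc(O[Si](C)(C)C(C)(C)C)cc2)c(CCc2ccc(C=O)c(F)c2)c1 | intermediate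
11 | cesium 4-[2-[2-[2-[2-(3-fluoro-4-formylphenyl)ethyl]-4-methoxyphenyl]-3-methoxyphenyl]ethyl]phenolate (formed in the flask) | COc1ccc(-c2c(OC)cccc2CCc2ccc([O-])cc2)c(CCc2ccc(C=O)c(F)c2)c1.[Cs+] | intermediate
12 | macrocyclic aldehyde: 16-membered framework of the target with formyl in place of the ring B hydroxyl and methyl ethers on the ring A and ring D oxygens | COc1ccc2c(c1)CCc1ccc(C=O)c(c1)Oc1ccc(cc1)CCc1cccc(OC)c1-2 | intermediate
13 | formate ester of 14 at the ring B oxygen (formed in the flask) | COc1ccc2c(c1)CCc1ccc(OC=O)c(c1)Oc1ccc(cc1)CCc1cccc(OC)c1-2 | intermediate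
14 | ring A, ring D di-O-methyl derivative of the target (free hydroxyl on ring B) | COc1ccc2c(c1)CCc1ccc(O)c(c1)Oc1ccc(cc1)CCc1cccc(OC)c1-2 | intermediate
15 | target | Oc1ccc2c(c1)CCc1ccc(O)c(c1)Oc1ccc(cc1)CCc1cccc(O)c1-2 | target

Total step count: 7
Longest linear sequence: 7 steps (1 to 15; 2, 5 and 8 are bought)

Steps most likely to fail

Step 5. Ring closure may be too slow, since formyl is a weaker activator than nitro, so that intermolecular etherification to dimers and oligomers competes even at high dilution. The fallback sets out from styrene 7 and closes the same bond by copper catalysis, with the ring B oxygen in place from the start. Hydroboration to 9 and B-alkyl Suzuki coupling with 2-bromo-4-iodoanisole (PdCl2(dppf), aq K3PO4, THF, 60 °C; coupling at the C–I bond) should give the open-chain aryl bromide F1. TBAF in THF should free the ring C phenol F2. Ullmann macrocyclization (CuI, N,N-dimethylglycine, Cs2CO3, dioxane, 100 °C, high dilution) should give the tri-O-methyl derivative F3 of the target. BBr3 in CH2Cl2 then cleaves all three methyl ethers, and the route is rejoined at the target 15.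

Step 4. The alkylborane may transfer hydride to, or add to, the formyl group of 8, and protodeboronation may compete with a slow transmetalation. The fallback sets out from styrene 7 and avoids boron. Heck arylation with 8 (Pd(OAc)2, P(o-tol)3, Et3N, DMF, 100 °C) should give the E-stilbene aldehyde F4. Its C=C bond is then saturated chemoselectively (H2, Pd/C poisoned with Ph2S, EtOAc, rt; aldehyde, C–F bond and silyl ether are expected to survive), which returns to 10.

Step 2. Protodeboronation of the ortho-formyl boronic acid 5 may outrun the coupling, because oxidative addition and transmetalation at the doubly ortho-substituted bromide are slow. The fallback sets out from bromide 4 and uses zinc instead of boron. Bromine–lithium exchange (n-BuLi, THF, −78 °C) gives the aryllithium F5, and ZnCl2 converts it into the arylzinc chloride F6. Negishi coupling with 2-bromo-5-methoxybenzaldehyde (Pd2(dba)3, SPhos, THF, 60 °C) should return to aldehyde 6.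

Further compounds
F1 | step 5 | tert-butyl[4-[2-[2-[2-[2-(3-bromo-4-methoxyphenyl)ethyl]-4-methoxyphenyl]-3-methoxyphenyl]ethyl]phenoxy]dimethylsilane | COc1ccc(-c2c(OC)cccc2CCc2ccc(O[Si](C)(C)C(C)(C)C)cc2)c(CCc2ccc(OC)c(Br)c2)c1
F2 | step 5 | 4-[2-[2-[2-[2-(3-bromo-4-methoxyphenyl)ethyl]-4-methoxyphenyl]-3-methoxyphenyl]ethyl]phenol | COc1ccc(-c2c(OC)cccc2CCc2ccc(O)cc2)c(CCc2ccc(OC)c(Br)c2)c1
F3 | step 5 | tri-O-methyl derivative of the target | COc1ccc2c(c1)CCc1ccc(OC)c(c1)Oc1ccc(cc1)CCc1cccc(OC)c1-2
F4 | step 4 | 4-[(E)-2-[2-[2-[2-[4-(tert-butyldimethylsilyloxy)phenyl]ethyl]-6-methoxyphenyl]-5-methoxyphenyl]ethenyl]-2-fluorobenzaldehyde | COc1ccc(-c2c(OC)cccc2CCc2ccc(O[Si](C)(C)C(C)(C)C)cc2)c(/C=C/c2ccc(C=O)c(F)c2)c1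
F5 | step 2 | [2-[2-[4-(tert-butyldimethylsilyloxy)phenyl]ethyl]-6-methoxyphenyl]lithium | [Li]c1c(OC)cccc1CCc1ccc(O[Si](C)(C)C(C)(C)C)cc1
F6 | step 2 | [2-[2-[4-(tert-butyldimethylsilyloxy)phenyl]ethyl]-6-methoxyphenyl]zinc chloride | Cl[Zn]c1c(OC)cccc1CCc1ccc(O[Si](C)(C)C(C)(C)C)cc1
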